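## The problem

The target (31) joins two carbocycles through a five-carbon tether. The atom labels used throughout are:

- **Ring A:** C1a (quaternary epoxide carbon carrying the tether), C2a (epoxide CH), C3a and C6a (CHOH), C4a (alkene carbon carrying CH2OH), C5a (alkene CH).
- **Tether:** C1t (carbinol on C1a), C2t=C3t (Z, methyl on C3t), C4t=C5t (E).
- **Ring B:** C1b (CH carrying the tether), C2b (CMe2), C3b (CHOH), C4b and C5b (CH2), C6b (C(CH3)OH).

There are eight stereocentres (C1a, C2a, C3a, C6a, C1t, C1b, C3b, C6b) and two alkene geometries. The planar diene insulates the rings from each other, so each ring must be made as a single enantiomer on its own; only C1t lies close enough to be steered, by ring A. The epoxide is flanked by three carbinols (Payne migration under base, opening under acid), the C1t carbinol is dienylic (ionisation), and the Z alkene can isomerise, so the last steps must be near neutral and all six hydroxyls should be released in one mild operation. In ring A the hydroxyls at C3a and C6a are cis to each other across the C4a=C5a alkene and both trans to the oxirane. That is the pattern left when O2 adds across a cyclohexadiene on the face opposite an epoxide, which makes a benzene oxide the natural precursor. In ring B the three substituents at C1b, C3b and C6b are all equatorial with an axial methyl at C6b, the pattern of a chair epoxy-polyene closure followed by equatorial delivery of oxygen.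

## Retrosynthesis

**Unmasking.** Target 31 is traced to 30, in which every hydroxyl except the one at C1t is a silyl ether (four triethylsilyl, one tert-butyldimethylsilyl). One buffered fluoride treatment then ends the synthesis, and the C1t hydroxyl, formed last, never needs protection.

**C1t–C2t bond.** Cutting between the carbinol and the diene divides 30 into the ring A aldehyde 14 and the dienyllithium 29, generated from the (1Z,3E)-dienyl iodide 28. Against a cut at C3t–C4t (cross-coupling) or at C4t=C5t on the joined system, this cut unites two halves of similar size in the penultimate step. It lets ring A direct the new stereocentre and keeps both alkene geometries prefabricated on the cheaper fragment. The forward reaction must retain the Z geometry (iodine–lithium exchange does) and must attack the correct aldehyde face.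

**Ring A adjustments and resolution.** Aldehyde 14 comes from alcohol 13 and ester 12, the bis-silyl ether of diol 11. Diol 11 is obtained from racemic 10 by lipase resolution. The resolution is unavoidable because the arene oxide behind 10 racemises. It is placed immediately after the diol appears, where two secondary carbinols are free for the enzyme and nothing costly has yet been invested.

**C3a–O and C6a–O bonds (key disconnection).** Diol 10 is the reduction product of endoperoxide 9, and 9 is the [4+2] adduct of singlet oxygen with arene oxide 8. Stepwise alternatives (two ketone reductions, or epoxide openings) would need separate control at each carbinol and a separate introduction of the alkene. This cut sets both carbinols relative to the epoxide in one step and leaves C4a=C5a in place. Precursor 8 has a single stereochemical element, the oxirane.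

**Arene oxide.** Arene oxide 8 arises by double dehydrobromination of dibromo epoxide 7, made from dibromide 6 and cyclohexadiene 5. Diene 5 is the Diels–Alder adduct of silyloxymethyl diene 3 with methyl propiolate (4), which fixes the 1,4 relationship of ester and CH2O. Diene 3 comes from dienol 2 and 2-methyl-2-vinyloxirane (1).

**C4t=C5t bond.** Iodide 28 is cut at the E alkene into tetrazolyl sulfone 22 and (Z)-iodo enal 26. C5t is C1 of the geranyl chain, so it is already on ring B and only needs to become a sulfone. Enal 26 comes from iodo alcohol 25 and propargyl alcohol (23) via the chelated alkenylmagnesium 24, so the Z geometry is set on a three-carbon unit.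

**Ring B.** Sulfone 22 is traced through 21 and 20 to triol 19. The tertiary carbinol of 19 comes from spiro epoxide 18 and exocyclic alkene 17. The C1b–C2b bond of 17 is cut in a radical epoxy-polyene cyclisation of (R)-6,7-epoxygeranyl acetate (16), made from geranyl acetate (15). The catalyst sets C3b, the chair sets C1b, and the ring's axial methyl sets C6b.

## Roads not taken

**Alternative 1: quinone on a cyclopentadiene template.** The cut is at the two oxirane C–O bonds. Quinone diester A1 would be taken to its endo cyclopentadiene adduct A2, and Weitz–Scheffer epoxidation of the remaining ene-dione ester on the convex face would give A3. Two ketone reductions, a retro-Diels–Alder reaction to unveil C4a=C5a, and differentiation of the two esters would follow.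
- Merits: the oxirane face is fixed by the bicyclic template, and no peroxide or arene oxide is handled.
- In one respect it is better than the chosen plan: the initial Diels–Alder reaction could in principle be run with a chiral Lewis acid, so no resolution would be needed. The chosen plan must set a lipase resolution, and the loss of half the material, against this.
- Weak points: both carbinols must end up trans to the oxirane, and each reduction is a contest between the template's convex-face bias and the usual tendency of hydride to enter anti to an epoxide oxygen. The retro-Diels–Alder reaction must be run hot on an epoxy diol. The two esters differ only after that step.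
- The chosen plan sets the four oxygenated ring carbons in two steps (7 and 8) with the alkene already in place.

**Alternative 2: ketyl–olefin closure of ring B.** The cut is at C1b–C6b. SmI2 (divalent samarium) with HMPA would reduce the methyl ketone of keto vinyl sulfone A4 to a ketyl that adds 6-exo to the vinyl sulfone, giving hydroxy sulfone A5.
- In one respect it is better: A5 has the tertiary carbinol and the sulfonylmethyl group in place directly after ring closure. The chosen plan spends four steps (15–18) to reach the same point from its cyclisation product.
- Weak points: A4 needs its own enantioselective synthesis (C3b stereocentre, gem-dimethyl, vinyl sulfone, ketone). The phenyl sulfone calls for a reductive Julia sequence that an alkenyl iodide would not survive. The plan says nothing about ring A, the harder half.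
- The chosen plan reaches the ring B skeleton in two steps from geranyl acetate with catalyst control of C3b, and its central step solves ring A.

**Alternative 3: propyne as linchpin.** The cuts are at C1t–C2t and C3t–C4t together. Ni(cod)2 (zerovalent nickel) would join ring A aldehyde A6, propyne and ring B alkenylzinc chloride A7 through an oxanickelacycle to give A8.
- In one respect it is better: it is the most convergent endgame, setting the Z alkene by syn addition and dispensing with the iodo enal and the olefination (steps 20–22 here).
- Weak points: propyne must bond to the aldehyde at its CH terminus and not the methyl-bearing carbon. Direct addition of the alkenylzinc to the aldehyde and alkyne oligomerisation compete. Zerovalent nickel can insert into an oxirane next to a carbonyl. The C1t configuration would come from a metallacycle whose facial preference on this aldehyde is hard to predict. Two advanced fragments would be risked at once, and A6 still needs a ring A synthesis.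
- The chosen plan accepts three more steps on small fragments so that each geometry is secured before the halves meet.

Key step: step 7

Assumption: arene oxide 8 equilibrates with its oxepin valence tautomer and is therefore racemic; compounds 6–10 are racemic and are written as the enantiomer that leads to the target.

## Route

Step 1
Reactants: 1 2-methyl-2-vinyloxirane
Product: 2 2-methylidenebut-3-en-1-ol
Conditions: LiN(i-Pr)2 (1.5 equiv), Et2O, 0 °C to rt; aq. NH4Cl
Reagents that add atoms: none
Why: Base-induced isomerisation of an epoxide to an allylic alcohol; the amide removes a methyl proton and the ring opens to the dienyl alkoxide, and only the methyl group offers such a proton.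

Step 2
Reactants: 2 2-methylidenebut-3-en-1-ol
Product: 3 tert-butyl(dimethyl)[(2-methylidenebut-3-en-1-yl)oxy]silane
Conditions: t-BuMe2SiCl, imidazole, CH2Cl2, 0 °C to rt
Reagents that add atoms: tert-butyldimethylsilyl chloride, CC(C)(C)[Si](C)(C)Cl
Why: Routine silylation of a primary allylic alcohol; the ether must last through bromination, peracid and amidine base.

Step 3
Reactants: 3 silyloxymethyl diene; 4 methyl propiolate
Product: 5 methyl 4-({[tert-butyl(dimethyl)silyl]oxy}methyl)cyclohexa-1,4-diene-1-carboxylate
Conditions: EtAlCl2 (0.3 equiv), CH2Cl2, −20 °C to rt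
Reagents that add atoms: none
Why: Diels–Alder reaction of a 2-substituted butadiene with an alkynoate; the diene terminus next to the substituted carbon pairs with the β-carbon of the propiolate (the 1,4 or "para" orientation), and Lewis-acid activation of the ester should sharpen this preference.

Step 4
Reactants: 5 cyclohexadiene ester
Product: 6 methyl trans-4,5-dibromo-4-({[tert-butyl(dimethyl)silyl]oxy}methyl)cyclohex-1-ene-1-carboxylate (racemic)
Conditions: Br2 (1.0 equiv), CH2Cl2, −78 °C
Reagents that add atoms: bromine, BrBr
Why: Electrophilic anti addition to the electron-rich trisubstituted alkene, which reacts far faster than the ester-deactivated one; both new stereocentres vanish again in step 6.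

Step 5
Reactants: 6 dibromo enoate
Product: 7 methyl trans-3,4-dibromo-4-({[tert-butyl(dimethyl)silyl]oxy}methyl)-7-oxabicyclo[4.1.0]heptane-1-carboxylate (racemic, both epoxide diastereomers)
Conditions: CF3CO3H [from (CF3CO)2O and H2O2·urea], Na2HPO4, CH2Cl2, 0 °C to reflux
Reagents that add atoms: trifluoroperacetic acid, OOC(=O)C(F)(F)F
Why: Electrophilic epoxidation of an α,β-unsaturated ester needs the strongest common peracid; the phosphate buffer protects the silyl ether, and the facial outcome is irrelevant because both diastereomers converge in step 6.

Step 6
Reactants: 7 dibromo epoxide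
Product: 8 methyl 4-({[tert-butyl(dimethyl)silyl]oxy}methyl)-7-oxabicyclo[4.1.0]hepta-2,4-diene-1-carboxylate (arene oxide, racemic)
Conditions: DBU (4 equiv), THF, 0 °C to rt
Reagents that add atoms: none
Why: Double E2 dehydrobromination, the standard entry to arene oxides from dibromo epoxides; the anti hydrogens sit on the ring methylenes beside the oxirane and elimination toward the oxygen-bearing exocyclic carbon is disfavoured, so both alkenes form in the ring. The ester on the oxirane carbon slows acid-induced aromatisation.

Step 7
Reactants: 8 arene oxide
Product: 9 methyl 9-({[tert-butyl(dimethyl)silyl]oxy}methyl)-3,6,7-trioxatricyclo[3.2.2.0^2,4]non-8-ene-2-carboxylate (peroxide bridge anti to the oxirane, racemic)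
Conditions: O2, tetraphenylporphyrin (1 mol%), visible light, CH2Cl2, −30 °C
Reagents that add atoms: dioxygen (as singlet oxygen), O=O
Why: Tetraphenylporphyrin sensitises triplet oxygen to singlet oxygen, which adds as a two-atom dienophile across C3a and C6a of the cyclohexadiene held s-cis in the benzene oxide tautomer, a concerted [4+2] cycloaddition. The closest known reaction type is the photooxygenation of benzene oxide–oxepin systems and of substituted arene oxides to anti epoxy endoperoxides. The 1,2-dioxine ring is closed in the cycloaddition itself, both C–O bonds forming on one face of the diene, so the oxygens at C3a and C6a must be cis to each other. Their configuration relative to C1a and C2a is set by the oxirane: the reagent approaches the diene face opposite the epoxide oxygen, the less hindered side and the one free of lone-pair repulsion. Three selectivities are needed: cycloaddition over the ene reaction at the silyloxymethyl-bearing alkene, reaction through the oxide and not the oxepin, and anti over syn approach. The first is secured by the cisoid cyclic diene, which reacts with singlet oxygen far faster than an isolated trisubstituted alkene; the second by the fast oxide–oxepin equilibrium, which feeds the only tautomer with a planar s-cis diene whatever its share (Curtin–Hammett); the third by the epoxide oxygen. Low temperature and the absence of base keep the endoperoxide from rearranging before it is reduced in step 8.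

Step 8
Reactants: 9 anti epoxy endoperoxide
Product: 10 methyl 2,5-dihydroxy-4-({[tert-butyl(dimethyl)silyl]oxy}methyl)-7-oxabicyclo[4.1.0]hept-3-ene-1-carboxylate (hydroxyls cis to each other and trans to the oxirane, racemic)
Conditions: thiourea (1.5 equiv), MeOH, 0 °C to rt
Reagents that add atoms: none
Why: Thiourea reduces the O–O bond of bicyclic endoperoxides without touching alkene, epoxide or ester; both C–O bonds stay, so the cis-1,4 relationship anti to the oxirane is carried over unchanged.

Step 9
Reactants: 10 racemic epoxy diol
Product: 11 the same epoxy diol as a single enantiomer (configuration of ring A of the target)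
Conditions: Burkholderia cepacia lipase (immobilised), vinyl acetate, t-BuOMe, 30 °C, stopped just past half conversion
Reagents that add atoms: none
Why: Lipase-catalysed kinetic resolution by transesterification of a cyclic allylic secondary alcohol; by the large/medium substituent model for these lipases the C6a carbinol of the unwanted enantiomer should be the one acetylated, so the target-series diol is recovered unchanged and separated from the monoacetate by chromatography.

Step 10
Reactants: 11 enantiopure epoxy diol
Product: 12 bis(triethylsilyl) ether of 11 at C3a–O and C6a–O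
Conditions: Et3SiCl (2.5 equiv), imidazole, DMAP (cat.), DMF, rt
Reagents that add atoms: chlorotriethylsilane, CC[Si](Cl)(CC)CC
Why: Standard silylation; triethylsilyl ethers survive hydride, periodinane and alkyllithium at low temperature and leave with the other silyl groups at the end.

Step 11
Reactants: 12 silylated epoxy ester
Product: 13 primary alcohol (CH2OH on C1a; ring A otherwise as in 12)
Conditions: i-Bu2AlH (2.5 equiv), CH2Cl2, −78 to −40 °C; Rochelle salt
Reagents that add atoms: none
Why: Hydride reduction of the ester to the primary alcohol; at low temperature the aluminium hydride does not open the oxirane.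

Step 12
Reactants: 13 epoxy alcohol
Product: 14 ring A epoxy aldehyde (CHO on C1a)
Conditions: Dess–Martin periodinane, NaHCO3, CH2Cl2, 0 °C to rt
Reagents that add atoms: none
Why: Mild buffered oxidation of a primary alcohol; the aldehyde has no α-hydrogen and cannot epimerise or enolise.

Step 13
Reactants: 15 geranyl acetate
Product: 16 (2E)-5-[(2R)-3,3-dimethyloxiran-2-yl]-3-methylpent-2-en-1-yl acetate
Conditions: D-fructose-derived Shi ketone (0.3 equiv), KHSO5 (Oxone), K2CO3, Bu4NHSO4, MeCN–CH2(OMe)2–aq. Na2B4O7 buffer, 0 °C
Reagents that add atoms: potassium peroxymonosulfate, [K+].OOS(=O)(=O)[O-]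
Why: Shi epoxidation through a chiral dioxirane; the distal trisubstituted alkene is the more electron-rich (the allylic acetate deactivates the other), and the spiro transition state of this ketone delivers oxygen to the face that gives the (R)-epoxide, the future C3b.

Step 14
Reactants: 16 (R)-epoxygeranyl acetate
Product: 17 [(1S,3R)-3-hydroxy-2,2-dimethyl-6-methylidenecyclohexyl]methyl acetate
Conditions: Cp2TiCl2 (2.2 equiv), Mn dust, THF, rt, degassed; 1 M HCl
Reagents that add atoms: none
Why: Radical epoxy-polyene cyclisation: Cp2TiCl (trivalent titanium, formed in the flask) opens the epoxide homolytically to the tertiary radical, which adds 6-endo to the E alkene through a chair with the titanoxy and acetoxymethyl groups equatorial, setting C1b cis to C3b. A second Cp2TiCl captures the ring radical and β-hydride elimination leaves the exocyclic alkene.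

Step 15
Reactants: 17 hydroxy alkene
Product: 18 spiro epoxide of 17 (oxirane oxygen equatorial on C6b and trans to the acetoxymethyl group)
Conditions: m-CPBA, NaHCO3, CH2Cl2, 0 °C
Reagents that add atoms: m-chloroperbenzoic acid, OOC(=O)c1cccc(Cl)c1
Why: Peracid epoxidation of a methylidenecyclohexane; the axial methyl on C2b blocks the axial trajectory, so oxygen is delivered equatorially, which fixes C6b.

Step 16
Reactants: 18 spiro epoxide
Product: 19 (1R,2S,4R)-2-(hydroxymethyl)-1,3,3-trimethylcyclohexane-1,4-diol
Conditions: LiAlH4 (3 equiv), THF, 0 °C to reflux; aqueous work-up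
Reagents that add atoms: none
Why: Hydride opens the oxirane at its unhindered methylene terminus (SN2), which becomes the axial methyl and leaves the equatorial tertiary hydroxyl; the acetate is reduced off in the same operation.

Step 17
Reactants: 19 triol
Product: 20 1-phenyl-1H-tetrazol-5-yl sulfide at C5t (secondary and tertiary hydroxyls free)
Conditions: 1-phenyl-1H-tetrazole-5-thiol, PPh3, i-PrO2CN=NCO2i-Pr, THF, 0 °C to rt
Reagents that add atoms: 1-phenyl-1H-tetrazole-5-thiol, Sc1nnnn1-c1ccccc1
Why: Mitsunobu thioetherification; only the primary hydroxyl forms an alkoxyphosphonium ion that the acidic thiol can displace, while the neopentylic secondary and the tertiary hydroxyl stay untouched.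

Step 18
Reactants: 20 sulfide
Product: 21 1-phenyl-1H-tetrazol-5-yl sulfone at C5t
Conditions: (NH4)6Mo7O24·4H2O (0.1 equiv), 30% H2O2, EtOH, 0 °C to rt
Reagents that add atoms: hydrogen peroxide, OO
Why: Molybdate-catalysed peroxide oxidation of sulfide to sulfone, the usual second step toward Julia–Kocienski reagents; free hydroxyls are tolerated.

Step 19
Reactants: 21 dihydroxy sulfone
Product: 22 bis(triethylsilyl) ether of 21 at C3b–O and C6b–O
Conditions: Et3SiOTf (3 equiv), 2,6-lutidine, CH2Cl2, −78 to 0 °C
Reagents that add atoms: triethylsilyl trifluoromethanesulfonate, CC[Si](CC)(CC)OS(=O)(=O)C(F)(F)F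
Why: The silyl triflate is reactive enough to cap the tertiary hydroxyl as well as the secondary one, so no acidic proton remains for the two organometallic steps ahead.

Step 20
Reactants: 23 prop-2-yn-1-ol
Product: 25 (2Z)-3-iodo-2-methylprop-2-en-1-ol, via 3-methyl-2,5-dihydro-1,2-oxamagnesole 24 (not isolated)
Conditions: MeMgBr (3 equiv), CuI (0.1 equiv), THF, −10 °C to rt; then I2, −78 to 0 °C
Reagents that add atoms: methylmagnesium bromide, C[Mg]Br; iodine, II
Why: Copper-catalysed carbomagnesiation of the propargylic alkoxide puts methyl on the internal carbon and magnesium on the terminus in a five-membered chelate with the alkoxide; iodinolysis with retention gives the alkenyl iodide with iodine cis to the hydroxymethyl group.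

Step 21
Reactants: 25 (Z)-iodo allylic alcohol
Product: 26 (2Z)-3-iodo-2-methylprop-2-enal
Conditions: MnO2 (15 equiv), CH2Cl2, rt, dark; used at once
Reagents that add atoms: none
Why: Heterogeneous oxidation of an allylic alcohol under neutral conditions, which gives the (Z)-β-iodo enal no acid or nucleophile by which to isomerise.

Step 22
Reactants: 22 ring B sulfone; 26 (Z)-iodo enal
Product: 28 (1Z,3E)-1-iodo-2-methyl-4-(ring B)buta-1,3-diene with ring B as its bis(triethylsilyl) ether, via potassium sulfonyl carbanion 27 (not isolated)
Conditions: KN(SiMe3)2 (1.05 equiv), MeOCH2CH2OMe, −60 °C; then 26, −60 °C to rt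
Reagents that add atoms: none
Why: Julia–Kocienski olefination: the metalated tetrazolyl sulfone adds to the aldehyde, then Smiles rearrangement and loss of SO2 and tetrazolate give the alkene. A β-branched sulfone with a potassium counterion in a coordinating ether should favour the (E)-alkene, and the alkenyl iodide geometry is not involved.

Step 23
Reactants: 28 dienyl iodide; 14 ring A epoxy aldehyde
Product: 30 derivative of the target with free C1t hydroxyl and five silyl ethers (four triethylsilyl plus tert-butyldimethylsilyl on the primary oxygen), via dienyllithium 29 (not isolated)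
Conditions: t-BuLi (2.1 equiv relative to 28), Et2O, −78 °C; then 14, Et2O, −78 °C; aq. NH4Cl
Reagents that add atoms: none
Why: Iodine–lithium exchange retains alkene geometry and the alkenyllithium adds 1,2 to the non-enolisable aldehyde. In the dipole-minimised (Cornforth) arrangement, with C=O anti to the oxirane C–O bond, the nucleophile should enter on the epoxide face past the hydrogen on C6a, clear of the oxirane ring and of the silyloxy group on the lower face, giving the anti epoxy carbinol, (S) at C1t.

Step 24
Reactants: 30 pentasilyl ether
Product: 31 target
Conditions: HF·pyridine, pyridine, THF, 0 °C to rt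
Reagents that add atoms: none
Why: Fluoride-driven cleavage of all five silyl ethers under buffered, weakly acidic conditions; basic fluoride could set off Payne migration of the oxirane among the freed alkoxides and strong acid would ionise the dienylic carbinol.

## Compound list

1 | 2-methyl-2-vinyloxirane (racemic) | CC1(C=C)CO1 | starting material
2 | 2-methylidenebut-3-en-1-ol | C=CC(=C)CO | intermediate
3 | tert-butyl(dimethyl)[(2-methylidenebut-3-en-1-yl)oxy]silane | C=CC(=C)CO[Si](C)(C)C(C)(C)C | intermediate
4 | methyl propiolate | C#CC(=O)OC | starting material
5 | methyl 4-({[tert-butyl(dimethyl)silyl]oxy}methyl)cyclohexa-1,4-diene-1-carboxylate | COC(=O)C1=CCC(CO[Si](C)(C)C(C)(C)C)=CC1 | intermediate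
6 | methyl trans-4,5-dibromo-4-(silyloxymethyl)cyclohex-1-ene-1-carboxylate, racemic | COC(=O)C1=CC[C@](Br)(CO[Si](C)(C)C(C)(C)C)[C@H](Br)C1 | intermediate
7 | methyl trans-3,4-dibromo-4-(silyloxymethyl)-7-oxabicyclo[4.1.0]heptane-1-carboxylate, racemic, both epoxide diastereomers (oxirane centres left open) | COC(=O)C12OC1C[C@](Br)(CO[Si](C)(C)C(C)(C)C)[C@H](Br)C2 | intermediate
8 | methyl 4-(silyloxymethyl)-7-oxabicyclo[4.1.0]hepta-2,4-diene-1-carboxylate, arene oxide, racemic through its oxepin | COC(=O)[C@]12O[C@H]1C=C(CO[Si](C)(C)C(C)(C)C)C=C2 | intermediate
9 | anti epoxy endoperoxide, methyl 9-(silyloxymethyl)-3,6,7-trioxatricyclo[3.2.2.0^2,4]non-8-ene-2-carboxylate, racemic | COC(=O)[C@]12O[C@H]1[C@@H]3OO[C@H]2C=C3CO[Si](C)(C)C(C)(C)C | intermediate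
10 | methyl 2,5-dihydroxy-4-(silyloxymethyl)-7-oxabicyclo[4.1.0]hept-3-ene-1-carboxylate, hydroxyls cis to each other and trans to the oxirane, racemic | COC(=O)[C@]12O[C@H]1[C@H](O)C(CO[Si](C)(C)C(C)(C)C)=C[C@@H]2O | intermediate
11 | the same epoxy diol, single enantiomer of the target series | COC(=O)[C@]12O[C@H]1[C@H](O)C(CO[Si](C)(C)C(C)(C)C)=C[C@@H]2O | intermediate
12 | bis(triethylsilyl) ether of 11 | COC(=O)[C@]12O[C@H]1[C@H](O[Si](CC)(CC)CC)C(CO[Si](C)(C)C(C)(C)C)=C[C@@H]2O[Si](CC)(CC)CC | intermediate
13 | ring A primary alcohol (CH2OH on C1a) | OC[C@]12O[C@H]1[C@H](O[Si](CC)(CC)CC)C(CO[Si](C)(C)C(C)(C)C)=C[C@@H]2O[Si](CC)(CC)CC | intermediate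
14 | ring A epoxy aldehyde (CHO on C1a) | O=C[C@]12O[C@H]1[C@H](O[Si](CC)(CC)CC)C(CO[Si](C)(C)C(C)(C)C)=C[C@@H]2O[Si](CC)(CC)CC | intermediate
15 | geranyl acetate | CC(C)=CCC/C(C)=C/COC(C)=O | starting material
16 | (2E)-5-[(2R)-3,3-dimethyloxiran-2-yl]-3-methylpent-2-en-1-yl acetate | CC(=O)OC/C=C(\C)CC[C@H]1OC1(C)C | intermediate
17 | [(1S,3R)-3-hydroxy-2,2-dimethyl-6-methylidenecyclohexyl]methyl acetate | CC(=O)OC[C@@H]1C(C)(C)[C@H](O)CCC1=C | intermediate
18 | spiro epoxide of 17, oxirane oxygen equatorial and trans to the acetoxymethyl group | CC(=O)OC[C@@H]1C(C)(C)[C@H](O)CC[C@]12CO2 | intermediate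
19 | (1R,2S,4R)-2-(hydroxymethyl)-1,3,3-trimethylcyclohexane-1,4-diol | OC[C@@H]1C(C)(C)[C@H](O)CC[C@@]1(C)O | intermediate
20 | ring B 1-phenyltetrazolyl sulfide (diol free) | C(Sc2nnnn2-c2ccccc2)[C@@H]1C(C)(C)[C@H](O)CC[C@@]1(C)O | intermediate
21 | ring B 1-phenyltetrazolyl sulfone (diol free) | C(S(=O)(=O)c2nnnn2-c2ccccc2)[C@@H]1C(C)(C)[C@H](O)CC[C@@]1(C)O | intermediate
22 | ring B sulfone, bis(triethylsilyl) ether | C(S(=O)(=O)c2nnnn2-c2ccccc2)[C@@H]1C(C)(C)[C@H](O[Si](CC)(CC)CC)CC[C@@]1(C)O[Si](CC)(CC)CC | intermediate
23 | prop-2-yn-1-ol | C#CCO | starting material
24 | 3-methyl-2,5-dihydro-1,2-oxamagnesole (chelated alkenylmagnesium alkoxide, not isolated) | CC1=C[Mg]OC1 | intermediate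
25 | (2Z)-3-iodo-2-methylprop-2-en-1-ol | OC/C(C)=C\I | intermediate
26 | (2Z)-3-iodo-2-methylprop-2-enal | O=C/C(C)=C\I | intermediate
27 | potassium salt of the α-sulfonyl carbanion of 22 (not isolated) | [K+].[CH-](S(=O)(=O)c2nnnn2-c2ccccc2)[C@@H]1C(C)(C)[C@H](O[Si](CC)(CC)CC)CC[C@@]1(C)O[Si](CC)(CC)CC | intermediate
28 | (1Z,3E)-1-iodo-2-methyl-4-(ring B)buta-1,3-diene, ring B as bis(triethylsilyl) ether | I\C=C(C)/C=C/[C@@H]1C(C)(C)[C@H](O[Si](CC)(CC)CC)CC[C@@]1(C)O[Si](CC)(CC)CC | intermediate
29 | (1Z,3E)-dienyllithium from 28 (not isolated) | [Li]\C=C(C)/C=C/[C@@H]1C(C)(C)[C@H](O[Si](CC)(CC)CC)CC[C@@]1(C)O[Si](CC)(CC)CC | intermediate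
30 | derivative of the target with free (S)-C1t hydroxyl, four triethylsilyl ethers and one tert-butyldimethylsilyl ether | CC(=C/[C@H](O)[C@]12O[C@H]1[C@H](O[Si](CC)(CC)CC)C(CO[Si](C)(C)C(C)(C)C)=C[C@@H]2O[Si](CC)(CC)CC)/C=C/[C@@H]1C(C)(C)[C@H](O[Si](CC)(CC)CC)CC[C@@]1(C)O[Si](CC)(CC)CC | intermediate
31 | target | CC(=C/[C@H](O)[C@]12O[C@H]1[C@H](O)C(CO)=C[C@@H]2O)/C=C/[C@@H]1C(C)(C)[C@H](O)CC[C@@]1(C)O | target

## Step count and least certain steps

Total: 24 steps. Longest linear sequence: 14 steps (steps 1–12, 23, 24). Ring B branch: steps 13–19; enal branch: steps 20–21; union in step 22.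

**Step 7 (key step).** The most likely failure is loss of material around the cycloaddition, not wrong facial selectivity. The arene oxide can aromatise before it reacts, an ene reaction at the silyloxymethyl-bearing alkene can compete, and the endoperoxide can rearrange thermally to a bis-epoxide or fragment under traces of base (Kornblum–DeLaMare) before reduction. The fallback installs the same two C–O bonds without a peroxide. It sets out from 8: buffered m-CPBA should epoxidise the more electron-rich C3a=C4a alkene on the face opposite the first oxirane to give the anti bis-epoxide F1. Pd(PPh3)4 (zerovalent palladium) with acetic acid then ionises the vinyl epoxide at C4a with inversion and returns acetate at C6a with a second inversion, giving the racemic cis-1,4 hydroxy acetate F2. Methanolysis (K2CO3, MeOH) comes back to the route at 10.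

**Step 9.** The enzyme may discriminate poorly between the enantiomers, because each offers two carbinols of different local shape and acylation at C3a of the wanted enantiomer could compete with acylation at C6a of the unwanted one. The fallback is a classical resolution. It sets out from 10: both hydroxyls are esterified with (S)-O-methylmandelic acid (DCC, DMAP) to give the target-series bis-(S)-O-methylmandelate F3 and the diastereomeric bis-ester of the other enantiomer F4, which are separated by chromatography or crystallisation. Methanolysis of F3 (K2CO3, MeOH, 0 °C) comes back to the route at 11.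

**Step 23.** Facial selectivity at the aldehyde may be poor or reversed if a lithium chelate with the oxirane oxygen or attack from the lower face competes with the Cornforth pathway; silyl migration to the new alkoxide is a lesser risk. The fallback sets out from 14 and 28 and takes their coupling product on in whatever C1t ratio it forms, the unwanted C1t epimer F5 included. Dess–Martin oxidation gives the dienone F6. Reduction under Corey–Bakshi–Shibata control with (R)-2-methyl-CBS-oxazaborolidine and BH3·SMe2 (on the premise that the quaternary oxirane carbon acts as the large group) comes back to the route at 30.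

**Step 22.** Two processes threaten the diene geometry: incomplete E selectivity in the addition of the sulfonyl anion to a conjugated aldehyde, and erosion of the Z iodoalkene by conjugate addition–elimination at the β-iodo enal. The fallback reverses the polarity and avoids the enal. It sets out from 19 and 25. Triol 19 is persilylated (Et3SiOTf, 2,6-lutidine) to the tris(triethylsilyl) ether F7, whose primary silyl ether is cleaved and oxidised in one pot under Swern conditions to the ring B aldehyde F8. Alcohol 25 is converted (CBr4, PPh3) into the allylic bromide F9 and then (PBu3, MeCN) into the tributylphosphonium bromide F10. Wittig reaction of F10 (LiN(SiMe3)2, THF, −78 °C) with F8 comes back to the route at 28; allylic trialkylphosphonium ylides are known to favour (E)-dienes.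

**Step 24.** Prolonged exposure to HF, needed for the hindered tertiary silyl ether on C6b, may open the oxirane or ionise the dienylic carbinol before the last silyl group has left. The fallback moves the ring B deprotection ahead of the coupling. It sets out from 28 (and uses 14): mild methanolysis (pyridinium p-toluenesulfonate, MeOH) gives the dienyl iodide diol F11. Nozaki–Hiyama–Kishi coupling of F11 with 14 (CrCl2, divalent chromium, with catalytic NiCl2, DMSO) tolerates the free hydroxyls and gives the tris-silyl ether F12. Only the three more labile ring A silyl ethers then remain, to be removed with Et3N·3HF in MeCN, which comes back to the route at 31.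

## Further compounds

F1 | step 7 | anti bis-epoxide of the arene oxide (second oxirane on C3a–C4a, opposite face), racemic | COC(=O)[C@]12O[C@H]1[C@@H]3O[C@]3(CO[Si](C)(C)C(C)(C)C)C=C2
F2 | step 7 | C6a acetate of 10 (cis-1,4 hydroxy acetate), racemic | COC(=O)[C@]12O[C@H]1[C@H](O)C(CO[Si](C)(C)C(C)(C)C)=C[C@@H]2OC(C)=O
F3 | step 9 | bis-(S)-O-methylmandelate of 11 | COC(=O)[C@]12O[C@H]1[C@H](OC(=O)[C@@H](OC)c3ccccc3)C(CO[Si](C)(C)C(C)(C)C)=C[C@@H]2OC(=O)[C@@H](OC)c3ccccc3
F4 | step 9 | bis-(S)-O-methylmandelate of the enantiomer of 11 | COC(=O)[C@@]12O[C@@H]1[C@@H](OC(=O)[C@@H](OC)c3ccccc3)C(CO[Si](C)(C)C(C)(C)C)=C[C@H]2OC(=O)[C@@H](OC)c3ccccc3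
F5 | step 23 | C1t epimer of 30 | CC(=C/[C@@H](O)[C@]12O[C@H]1[C@H](O[Si](CC)(CC)CC)C(CO[Si](C)(C)C(C)(C)C)=C[C@@H]2O[Si](CC)(CC)CC)/C=C/[C@@H]1C(C)(C)[C@H](O[Si](CC)(CC)CC)CC[C@@]1(C)O[Si](CC)(CC)CC
F6 | step 23 | C1t dienone from 30 | CC(=C/C(=O)[C@]12O[C@H]1[C@H](O[Si](CC)(CC)CC)C(CO[Si](C)(C)C(C)(C)C)=C[C@@H]2O[Si](CC)(CC)CC)/C=C/[C@@H]1C(C)(C)[C@H](O[Si](CC)(CC)CC)CC[C@@]1(C)O[Si](CC)(CC)CC
F7 | step 22 | tris(triethylsilyl) ether of 19 | CC[Si](CC)(CC)OC[C@@H]1C(C)(C)[C@H](O[Si](CC)(CC)CC)CC[C@@]1(C)O[Si](CC)(CC)CC
F8 | step 22 | ring B aldehyde, bis(triethylsilyl) ether | O=C[C@@H]1C(C)(C)[C@H](O[Si](CC)(CC)CC)CC[C@@]1(C)O[Si](CC)(CC)CC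
F9 | step 22 | (1Z)-3-bromo-1-iodo-2-methylprop-1-ene | BrC/C(C)=C\I
F10 | step 22 | tributyl[(2Z)-3-iodo-2-methylprop-2-en-1-yl]phosphonium bromide | CCCC[P+](CCCC)(CCCC)C/C(C)=C\I.[Br-]
F11 | step 24 | (1Z,3E)-dienyl iodide with free ring B diol | I\C=C(C)/C=C/[C@@H]1C(C)(C)[C@H](O)CC[C@@]1(C)O
F12 | step 24 | the target silylated only on the three ring A oxygens | CC(=C/[C@H](O)[C@]12O[C@H]1[C@H](O[Si](CC)(CC)CC)C(CO[Si](C)(C)C(C)(C)C)=C[C@@H]2O[Si](CC)(CC)CC)/C=C/[C@@H]1C(C)(C)[C@H](O)CC[C@@]1(C)O
A1 | alternative 1 | dimethyl 3,6-dioxocyclohexa-1,4-diene-1,4-dicarboxylate | COC(=O)C1=CC(=O)C(C(=O)OC)=CC1=O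
A2 | alternative 1 | endo cyclopentadiene adduct of A1 | COC(=O)C1=CC(=O)[C@]2(C(=O)OC)[C@@H]3C=C[C@@H](C3)[C@@H]2C1=O
A3 | alternative 1 | convex-face epoxide of A2 | COC(=O)[C@]12O[C@H]1C(=O)[C@]3(C(=O)OC)[C@@H]4C=C[C@@H](C4)[C@@H]3C2=O
A4 | alternative 2 | (E)-keto vinyl sulfone, acyclic ring B precursor | CC(=O)CC[C@@H](O[Si](C)(C)C(C)(C)C)C(C)(C)/C=C/S(=O)(=O)c1ccccc1
A5 | alternative 2 | ring B hydroxy phenyl sulfone | O=S(=O)(C[C@@H]1C(C)(C)[C@H](O[Si](C)(C)C(C)(C)C)CC[C@@]1(C)O)c1ccccc1
A6 | alternative 3 | ring A epoxy aldehyde, tris(tert-butyldimethylsilyl) ether | O=C[C@]12O[C@H]1[C@H](O[Si](C)(C)C(C)(C)C)C(CO[Si](C)(C)C(C)(C)C)=C[C@@H]2O[Si](C)(C)C(C)(C)C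
A7 | alternative 3 | (E)-alkenylzinc chloride of ring B | Cl[Zn]/C=C/[C@@H]1C(C)(C)[C@H](O[Si](C)(C)C(C)(C)C)CC[C@@]1(C)O[Si](CC)(CC)CC
A8 | alternative 3 | the target with five hydroxyls silylated and the C1t hydroxyl free | CC(=C/[C@H](O)[C@]12O[C@H]1[C@H](O[Si](C)(C)C(C)(C)C)C(CO[Si](C)(C)C(C)(C)C)=C[C@@H]2O[Si](C)(C)C(C)(C)C)/C=C/[C@@H]1C(C)(C)[C@H](O[Si](C)(C)C(C)(C)C)CC[C@@]1(C)O[Si](CC)(CC)CC
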